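**Retrosynthetic overview**

1. The route rests on the fully substituted benzene ring C4a–C5–C6–C7–C8–C8a with O1 on C8a, read as a folded triketide: C8a, O1 and C4a are the carbonyl carbon, the ring oxygen and the α-methylene of a δ-lactone (oxane ring O1–C2–C3–C4–C4a–C8a); C5–C8 come from methyl acetoacetate, and the lactone carbonyl oxygen leaves as water.
2. Late disconnections: the C6 and C8 formyl groups (Vilsmeier–Haack); the ten-membered ring at its C(CH3)=CH bond (ring-closing metathesis); the arene at C4a–C5 (Claisen closure of a 2-ylidene-oxane β-keto ester, then enolisation); C8a–C8 (acetoacetate dianion on the lactone).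
3. Lactone: isobutyl at C4 by cuprate addition to the unsaturated lactone; C4=C4a by Z-selective olefination; the C3 side chain by SN2 opening of an epoxy alcohol; C2/C3 by Sharpless epoxidation of an E-allylic alcohol built from ozonised (R)-α-terpineol.
4. Ring order: oxane ring (as lactone, step 9), then benzene ring (step 13), then ten-membered carbocycle (step 14).

Key step: step 13

Remark: atom numbers are those of the chroman core (O1, C2, C3, C4, C4a, C5–C8, C8a); the ring olefin is taken as Z, as written in the SMILES; the tertiary alcohol is carried as its triethylsilyl ether from step 1 to step 16.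

**Route**

Step 1
Reactants: 1 (R)-α-terpineol
Product: 2 triethyl({2-[(1R)-4-methylcyclohex-3-en-1-yl]propan-2-yl}oxy)silane
Conditions: Et3SiOTf, 2,6-lutidine, CH2Cl2, 0 °C
Reagents that add atoms: triethylsilyl trifluoromethanesulfonate, CC[Si](CC)(CC)OS(=O)(=O)C(F)(F)F
Why: Silylation of a tertiary alcohol with a silyl triflate under lutidine buffering is routine and masks the hydroxyl that would otherwise trap the aldehyde of step 2 as a lactol; the stereocentre is not touched.

Step 2
Reactants: 2 silyl ether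
Product: 4 (3R)-6-oxo-3-[2-(triethylsilyloxy)propan-2-yl]heptanal, via secondary ozonide 3 (not isolated)
Conditions: O3, CH2Cl2, −78 °C; then PPh3, −78 °C to rt
Reagents that add atoms: ozone, [O-][O+]=O
Why: Ozonolysis with reductive work-up cleaves the only olefin and gives in one operation the methyl ketone (future C2 with its methyl group) and the aldehyde arm, without involving the stereocentre.

Step 3
Reactants: 4 keto aldehyde
Product: 5 (5R)-5-[2-(triethylsilyloxy)propan-2-yl]oct-7-en-2-one
Conditions: Ph3PCH3Br, KN(SiMe3)2, THF, 0 °C; then 4, −78 °C to −20 °C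
Reagents that add atoms: methylenetriphenylphosphorane (made from methyltriphenylphosphonium bromide), C=P(c1ccccc1)(c1ccccc1)c1ccccc1
Why: Wittig methylenation with one equivalent of the unstabilised ylide at low temperature should take the aldehyde and leave the slower methyl ketone.

Step 4
Reactants: 5 methyl ketone; 6 triethyl phosphonoacetate
Product: 7 ethyl (2E,6R)-3-methyl-6-[2-(triethylsilyloxy)propan-2-yl]nona-2,8-dienoate
Conditions: NaH, THF, 0 °C to 50 °C; the minor Z isomer is removed by chromatography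
Reagents that add atoms: none
Why: Horner–Wadsworth–Emmons olefination of a methyl ketone should favour the E trisubstituted enoate (ester trans to the longer chain), the geometry that step 6 converts into the C2/C3 relationship.

Step 5
Reactants: 7 enoate
Product: 8 (2E,6R)-3-methyl-6-[2-(triethylsilyloxy)propan-2-yl]nona-2,8-dien-1-ol
Conditions: iBu2AlH, CH2Cl2, −78 °C; aq. potassium sodium tartrate
Reagents that add atoms: none
Why: 1,2-Reduction of the enoate with diisobutylaluminium hydride gives the allylic alcohol and leaves the silyl ether and both olefins alone.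

Step 6
Reactants: 8 allylic alcohol
Product: 9 [(2R,3R)-3-methyl-3-{(3R)-3-[2-(triethylsilyloxy)propan-2-yl]hex-5-en-1-yl}oxiran-2-yl]methanol
Conditions: Ti(OiPr)4 (cat.), D-(−)-diethyl tartrate (cat.), tBuOOH, 4 Å MS, CH2Cl2, −20 °C
Reagents that add atoms: tert-butyl hydroperoxide, CC(C)(C)OO
Why: Sharpless asymmetric epoxidation of a geraniol-type E-allylic alcohol is reagent-controlled; the D-(−)-tartrate ligand should deliver oxygen to the face that gives the (2R,3R)-epoxide and so fixes the future O1-bearing carbon C2, while the isolated terminal olefin does not react.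

Step 7
Reactants: 9 epoxy alcohol; 10 4-bromo-2-methylbut-1-ene
Product: 12 (2S,3R,6R)-3-methyl-2-(3-methylbut-3-en-1-yl)-6-[2-(triethylsilyloxy)propan-2-yl]non-8-ene-1,3-diol, via (3-methylbut-3-en-1-yl)magnesium bromide 11 (not isolated)
Conditions: 10, Mg, THF, rt; then CuI (10 mol%), 9, −30 °C to 0 °C; H2O
Reagents that add atoms: none
Why: Copper-catalysed Grignard opening of a 3,3-disubstituted 2,3-epoxy alcohol proceeds by SN2 attack at the secondary carbon (the fully substituted one is closed to substitution), so the side chain enters C3 with inversion and the 1,3-diol carries C2 and C3 in the configuration of the target.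

Step 8
Reactants: 12 diol
Product: 13 (2R,3R,6R)-3-hydroxy-3-methyl-2-(3-methylbut-3-en-1-yl)-6-[2-(triethylsilyloxy)propan-2-yl]non-8-enal
Conditions: TEMPO (cat.), PhI(OAc)2, CH2Cl2, rt
Reagents that add atoms: none
Why: Oxoammonium (TEMPO) oxidation takes only the primary alcohol, and the neutral medium should avoid epimerisation at C3 and retro-aldol cleavage of the β-hydroxy aldehyde.

Step 9
Reactants: 13 hydroxy aldehyde; 14 methyl [bis(2,2,2-trifluoroethoxy)phosphoryl]acetate
Product: 16 (5S,6R)-6-methyl-5-(3-methylbut-3-en-1-yl)-6-{(3R)-3-[2-(triethylsilyloxy)propan-2-yl]hex-5-en-1-yl}-5,6-dihydro-2H-pyran-2-one, via Z-enoate 15 (not isolated)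
Conditions: 14, KN(SiMe3)2, 18-crown-6, THF, −78 °C; then PPTS (cat.), toluene, 60 °C
Reagents that add atoms: none
Why: Still–Gennari olefination gives the Z-enoate, whose ester lies next to the tertiary C2 hydroxyl, and mild acid then closes the six-membered lactone that becomes the pyran ring of the target.

Step 10
Reactants: 16 unsaturated lactone; 17 isobutylmagnesium bromide
Product: 18 (4R,5S,6R)-6-methyl-5-(3-methylbut-3-en-1-yl)-4-(2-methylpropyl)-6-{(3R)-3-[2-(triethylsilyloxy)propan-2-yl]hex-5-en-1-yl}oxan-2-one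
Conditions: 17, CuBr·SMe2 (20 mol%), THF, −78 °C to −40 °C; H2O
Reagents that add atoms: none
Why: Copper-catalysed conjugate addition to a 5,6-dihydropyran-2-one occurs anti to the neighbouring side chain (C3 of the target) and anti to the axial methyl group on the quaternary carbon, which sets the isobutyl group trans at C4.

Step 11
Reactants: 18 lactone; 19 methyl acetoacetate
Product: 21 methyl 4-[(4R,5S,6R)-2-hydroxy-6-methyl-5-(3-methylbut-3-en-1-yl)-4-(2-methylpropyl)-6-{(3R)-3-[2-(triethylsilyloxy)propan-2-yl]hex-5-en-1-yl}oxan-2-yl]-3-oxobutanoate (hemiketal epimers), via dilithio methyl acetoacetate 20 (not isolated)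
Conditions: 19, LiN(iPr)2 (2 equiv per 19), THF, 0 °C; then 18, −78 °C to 0 °C; AcOH
Reagents that add atoms: none
Why: The terminal carbon of the acetoacetate dianion acylates on the lactone carbonyl (Claisen-type addition), forming the C8a–C8 bond, and the tertiary hydroxyl holds the resulting 3,5-dioxo ester as the cyclic hemiketal.

Step 12
Reactants: 21 hemiketal
Product: 22 methyl (4E)-4-[(4R,5S,6R)-6-methyl-5-(3-methylbut-3-en-1-yl)-4-(2-methylpropyl)-6-{(3R)-3-[2-(triethylsilyloxy)propan-2-yl]hex-5-en-1-yl}oxan-2-ylidene]-3-oxobutanoate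
Conditions: PPTS (cat.), 4 Å MS, toluene, 60 °C
Reagents that add atoms: none
Why: Acid-catalysed dehydration of the β-keto hemiketal should give the conjugated exocyclic enol ether (a vinylogous ester), expected as the E isomer with the ketone turned away from the ring oxygen.

Step 13
Reactants: 22 2-ylidene-oxane β-keto ester
Product: 24 (2R,3S,4S)-2-methyl-3-(3-methylbut-3-en-1-yl)-4-(2-methylpropyl)-2-{(3R)-3-[2-(triethylsilyloxy)propan-2-yl]hex-5-en-1-yl}-3,4-dihydro-2H-chromene-5,7-diol, via chromene-5,7-dione tautomer 23 (not isolated)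
Conditions: Mg(OMe)2 (4 equiv), MeOH, 65 °C; then 0.5 M aq. HCl, 0 °C
Reagents that add atoms: none
Why: Proposed new method: Mg(OMe)2 holds the β-keto ester as its magnesium chelate and reversibly removes a proton from the ring methylene C4a, the γ-position of the vinylogous ester O1–C8a=C8–C7=O, to give an extended dienolate whose γ-carbon adds to the chelated ester carbon C5; loss of methoxide gives dione 23, which enolises irreversibly to the benzene ring. The closest known reactions are the Mg(OMe)2-mediated Claisen (Dieckmann-type) cyclisations of 3,5-dioxo and 3,5,7-trioxo esters and their pyranone forms to phloroglucinols, and the Mg(OMe)2-mediated condensations at the vinylogous methyl group of 4-methoxy-6-methyl-2-pyranone; new here is that the C8a carbonyl is held as a cyclic enol ether, so the nucleophile is a γ-carbanion. The carbocycle C4a–C5–C6–C7–C8–C8a closes 6-exo-trig at the ester carbonyl. No stereocentre is created (C4a of 23 is lost on enolisation), and C2, C3 and C4 carry no hydrogen acidic enough for the base to reach. The step needs C-acylation at C4a over every other closure: attack by C6 or C8 would give four-membered rings, the ester is the only electrophile, and because O1 is an ether the usual escape of 3,5-dioxo esters to 4-hydroxy-2-pyranones and the loss of O1 are both shut off. Rotation about C8a–C8 in the dienolate brings C5 within reach of C4a whatever the olefin geometry of 22.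

Step 14
Reactants: 24 dihydroxychroman diene
Product: 25 triethylsilyl ether of the Z-cyclodecene-fused (2R,3S,4S)-5,7-dihydroxy-2-methyl-4-(2-methylpropyl)chroman (bridge C2–CH2–CH2–(R)-CH[C(CH3)2OSiEt3]–CH2–CH=C(CH3)–CH2–CH2–C3)
Conditions: second-generation Grubbs catalyst (10 mol%), toluene (0.5 mM), 80 °C, argon sparge
Reagents that add atoms: none
Why: Ring-closing metathesis should start at the monosubstituted allyl olefin and close onto the 1,1-disubstituted one; the two arms sit trans-diequatorial on neighbouring carbons of the rigid chroman, which keeps the termini close, and the less strained Z trisubstituted cyclodecene is the expected isomer.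

Step 15
Reactants: 25 macrocyclic dihydroxychroman
Product: 27 6,8-diformyl derivative of 25 (triethylsilyl ether of the target), via bis-iminium salt 26 (not isolated)
Conditions: POCl3, DMF, MeCN, 0 °C to rt; then H2O, 40 °C
Reagents that add atoms: N,N-dimethylformamide, CN(C)C=O; water, O
Why: Vilsmeier–Haack formylation of the phloroglucinol-type ring should occur at the two free positions C6 and C8, each ortho or para to all three oxygen donors, and hydrolysis of the bis-iminium salt gives the dialdehyde.

Step 16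
Reactants: 27 silyl ether
Product: 28 target CNP0570248.1
Conditions: HF·pyridine, THF, 0 °C to rt
Reagents that add atoms: none
Why: Fluoride-mediated desilylation frees the tertiary alcohol under conditions that should leave the hydrogen-bonded hydroxy aldehyde units and the ring olefin untouched.

**Compound list**

1 | (R)-α-terpineol | CC1=CC[C@H](C(C)(C)O)CC1 | starting material
2 | triethyl({2-[(1R)-4-methylcyclohex-3-en-1-yl]propan-2-yl}oxy)silane | CC1=CC[C@H](C(C)(C)O[Si](CC)(CC)CC)CC1 | intermediate
3 | secondary ozonide of 2, 1-methyl-4-[2-(triethylsilyloxy)propan-2-yl]-7,8,9-trioxabicyclo[4.2.1]nonane (4R in terpineol sense, bridgeheads unassigned) | CC12CC[C@@H](C(C)(C)O[Si](CC)(CC)CC)CC(OO1)O2 | intermediate (not isolated)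
4 | (3R)-6-oxo-3-[2-(triethylsilyloxy)propan-2-yl]heptanal | O=CC[C@H](C(C)(C)O[Si](CC)(CC)CC)CCC(C)=O | intermediate
5 | (5R)-5-[2-(triethylsilyloxy)propan-2-yl]oct-7-en-2-one | C=CC[C@H](C(C)(C)O[Si](CC)(CC)CC)CCC(C)=O | intermediate
6 | triethyl phosphonoacetate | CCOC(=O)CP(=O)(OCC)OCC | starting material
7 | ethyl (2E,6R)-3-methyl-6-[2-(triethylsilyloxy)propan-2-yl]nona-2,8-dienoate | C=CC[C@H](C(C)(C)O[Si](CC)(CC)CC)CC/C(C)=C/C(=O)OCC | intermediate
8 | (2E,6R)-3-methyl-6-[2-(triethylsilyloxy)propan-2-yl]nona-2,8-dien-1-ol | C=CC[C@H](C(C)(C)O[Si](CC)(CC)CC)CC/C(C)=C/CO | intermediate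
9 | [(2R,3R)-3-methyl-3-{(3R)-3-[2-(triethylsilyloxy)propan-2-yl]hex-5-en-1-yl}oxiran-2-yl]methanol | OC[C@H]1O[C@]1(C)CC[C@H](CC=C)C(C)(C)O[Si](CC)(CC)CC | intermediate
10 | 4-bromo-2-methylbut-1-ene | C=C(C)CCBr | starting material
11 | (3-methylbut-3-en-1-yl)magnesium bromide | C=C(C)CC[Mg]Br | intermediate (not isolated)
12 | (2S,3R,6R)-3-methyl-2-(3-methylbut-3-en-1-yl)-6-[2-(triethylsilyloxy)propan-2-yl]non-8-ene-1,3-diol | C=CC[C@H](C(C)(C)O[Si](CC)(CC)CC)CC[C@@](C)(O)[C@H](CO)CCC(C)=C | intermediate
13 | (2R,3R,6R)-3-hydroxy-3-methyl-2-(3-methylbut-3-en-1-yl)-6-[2-(triethylsilyloxy)propan-2-yl]non-8-enal | C=CC[C@H](C(C)(C)O[Si](CC)(CC)CC)CC[C@@](C)(O)[C@H](C=O)CCC(C)=C | intermediate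
14 | methyl [bis(2,2,2-trifluoroethoxy)phosphoryl]acetate | COC(=O)CP(=O)(OCC(F)(F)F)OCC(F)(F)F | starting material
15 | methyl (2Z,4S,5R,8R)-5-hydroxy-5-methyl-4-(3-methylbut-3-en-1-yl)-8-[2-(triethylsilyloxy)propan-2-yl]undeca-2,10-dienoate | C=CC[C@H](C(C)(C)O[Si](CC)(CC)CC)CC[C@@](C)(O)[C@H](/C=C\C(=O)OC)CCC(C)=C | intermediate (not isolated)
16 | (5S,6R)-6-methyl-5-(3-methylbut-3-en-1-yl)-6-{(3R)-3-[2-(triethylsilyloxy)propan-2-yl]hex-5-en-1-yl}-5,6-dihydro-2H-pyran-2-one | C=CC[C@H](C(C)(C)O[Si](CC)(CC)CC)CC[C@@]1(C)OC(=O)C=C[C@@H]1CCC(C)=C | intermediate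
17 | isobutylmagnesium bromide | CC(C)C[Mg]Br | starting material
18 | (4R,5S,6R)-6-methyl-5-(3-methylbut-3-en-1-yl)-4-(2-methylpropyl)-6-{(3R)-3-[2-(triethylsilyloxy)propan-2-yl]hex-5-en-1-yl}oxan-2-one | C=CC[C@H](C(C)(C)O[Si](CC)(CC)CC)CC[C@@]1(C)OC(=O)C[C@@H](CC(C)C)[C@@H]1CCC(C)=C | intermediate
19 | methyl acetoacetate | CC(=O)CC(=O)OC | starting material
20 | dilithio methyl acetoacetate (dianion of 19) | [Li+].[Li+].C=C([O-])C=C([O-])OC | intermediate (not isolated)
21 | methyl 4-[(4R,5S,6R)-2-hydroxy-6-methyl-5-(3-methylbut-3-en-1-yl)-4-(2-methylpropyl)-6-{(3R)-3-[2-(triethylsilyloxy)propan-2-yl]hex-5-en-1-yl}oxan-2-yl]-3-oxobutanoate (hemiketal epimers) | C=CC[C@H](C(C)(C)O[Si](CC)(CC)CC)CC[C@@]1(C)OC(O)(CC(=O)CC(=O)OC)C[C@@H](CC(C)C)[C@@H]1CCC(C)=C | intermediate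
22 | methyl (4E)-4-[(4R,5S,6R)-6-methyl-5-(3-methylbut-3-en-1-yl)-4-(2-methylpropyl)-6-{(3R)-3-[2-(triethylsilyloxy)propan-2-yl]hex-5-en-1-yl}oxan-2-ylidene]-3-oxobutanoate (key-step precursor) | C=CC[C@H](C(C)(C)O[Si](CC)(CC)CC)CC[C@@]2(C)O/C(=C/C(=O)CC(=O)OC)C[C@@H](CC(C)C)[C@@H]2CCC(C)=C | intermediate
23 | 2,3,4,4a-tetrahydro-5H-chromene-5,7(6H)-dione tautomer of 24 (C2, C3, C4 as in 24; C4a unassigned) | C=CC[C@H](C(C)(C)O[Si](CC)(CC)CC)CC[C@@]2(C)OC3=CC(=O)CC(=O)C3[C@@H](CC(C)C)[C@@H]2CCC(C)=C | intermediate (not isolated)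
24 | (2R,3S,4S)-2-methyl-3-(3-methylbut-3-en-1-yl)-4-(2-methylpropyl)-2-{(3R)-3-[2-(triethylsilyloxy)propan-2-yl]hex-5-en-1-yl}-3,4-dihydro-2H-chromene-5,7-diol (key-step product) | C=CC[C@H](C(C)(C)O[Si](CC)(CC)CC)CC[C@@]2(C)Oc3cc(O)cc(O)c3[C@@H](CC(C)C)[C@@H]2CCC(C)=C | intermediate
25 | Z-cyclodecene-fused (2R,3S,4S)-5,7-dihydroxy-2-methyl-4-(2-methylpropyl)chroman, bridge C2–CH2–CH2–(R)-CH[C(CH3)2OSiEt3]–CH2–CH=C(CH3)–CH2–CH2–C3 | C/C1=C/C[C@H](C(C)(C)O[Si](CC)(CC)CC)CC[C@@]2(C)Oc3cc(O)cc(O)c3[C@@H](CC(C)C)[C@@H]2CC1 | intermediate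
26 | 6,8-bis(dimethyliminiomethyl) derivative of 25, dichloride | C/C1=C/C[C@H](C(C)(C)O[Si](CC)(CC)CC)CC[C@@]2(C)Oc3c(C=[N+](C)C)c(O)c(C=[N+](C)C)c(O)c3[C@@H](CC(C)C)[C@@H]2CC1.[Cl-].[Cl-] | intermediate (not isolated)
27 | 6,8-diformyl derivative of 25 (triethylsilyl ether of the target) | C/C1=C/C[C@H](C(C)(C)O[Si](CC)(CC)CC)CC[C@@]2(C)Oc3c(C=O)c(O)c(C=O)c(O)c3[C@@H](CC(C)C)[C@@H]2CC1 | intermediate
28 | CNP0570248.1: Z-cyclodecene-fused (2R,3S,4S)-5,7-dihydroxy-2-methyl-4-(2-methylpropyl)chroman-6,8-dicarbaldehyde, bridge C2–CH2–CH2–(R)-CH[C(CH3)2OH]–CH2–CH=C(CH3)–CH2–CH2–C3 | C/C1=C/C[C@H](C(C)(C)O)CC[C@@]2(C)Oc3c(C=O)c(O)c(C=O)c(O)c3[C@@H](CC(C)C)[C@@H]2CC1 | target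

**Step count**

Total: 16 steps. Longest linear sequence: 16 steps (1 to 28).

**Steps most likely to fail**

1. Step 13 (bears the label "Proposed new method:"). The β-keto ester rests as its chelated enolate, so the ester carbon may be too poor an electrophile for the γ-carbanion and the closure may stall; methoxide may instead cleave the chain by retro-Claisen attack at C7. The fallback uses known chemistry, the domino Knoevenagel / o-quinone methide hetero-Diels–Alder reaction by which diformylphloroglucinol and isovaleraldehyde are joined to terpene olefins. It sets out from allylic alcohol 8. Appel bromination (CBr4, PPh3, CH2Cl2) would give (2E,6R)-1-bromo-3-methyl-6-[2-(triethylsilyloxy)propan-2-yl]nona-2,8-diene F1. Coupling with 2-methylallylmagnesium chloride (Li2CuCl4 cat., THF) would give the triene triethyl({2-[(4R,7E)-7,11-dimethyldodeca-1,7,11-trien-4-yl]propan-2-yl}oxy)silane F2, which holds the E trisubstituted olefin that becomes C2–C3. Heating F2 with 2,4,6-trihydroxybenzene-1,3-dicarbaldehyde and 3-methylbutanal (ethylenediammonium diacetate, toluene, 80 °C) would generate the o-quinone methide, which adds across the E olefin with O1 on the more substituted carbon. This would give (2R,3S,4S)-5,7-dihydroxy-2-methyl-3-(3-methylbut-3-en-1-yl)-4-(2-methylpropyl)-2-{(3R)-3-[2-(triethylsilyloxy)propan-2-yl]hex-5-en-1-yl}-3,4-dihydro-2H-chromene-6,8-dicarbaldehyde F3. The olefin geometry fixes the C2/C3 relationship, but the cycloaddition does not control the face relative to the remote stereocentre, is not fully selective at C4, and may also engage the 1,1-disubstituted olefin, so F3 would have to be separated from isomers. Ring-closing metathesis of F3 under the conditions of step 14 gives 27, where the fallback rejoins the route before step 16.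

2. Step 14. Closure of a ten-membered ring onto a 1,1-disubstituted olefin may lose to intermolecular metathesis of the allyl termini, or may give the olefin as a mixture of geometries. The fallback replaces olefin metathesis by a reductive carbonyl coupling and sets out from 24. Silylation of both phenols (tBuMe2SiCl, imidazole, DMF) would give the bis(tert-butyldimethylsilyl) ether of 24, F4. Lemieux–Johnson cleavage of both terminal olefins (OsO4 cat., NaIO4, 2,6-lutidine, dioxane/H2O) would give the keto aldehyde F5, whose C2 arm ends in CH2CHO and whose C3 arm ends in CH2CH2C(O)CH3. McMurry coupling with low-valent titanium (TiCl3(DME)1.5, Zn–Cu couple, DME, reflux, slow addition) would close the ten-membered ring at the C(CH3)=CH bond to the bis(tert-butyldimethylsilyl) ether of 25, F6. Bu4NF in THF at 0 °C would remove the two aryl silyl ethers and return 25, where the route continues with step 15.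

3. Step 15. Hydrogen chloride and the chloroiminium reagent may strip the tertiary silyl ether, with ionisation of the exposed alcohol, or add to the ring olefin; the second formylation may also stall on the deactivated ring. The fallback replaces the acidic iminium chemistry by magnesium phenoxide-directed formylation on the free alcohol and sets out from 25. HF·pyridine in THF would give the desilylated Z-cyclodecene-fused (2R,3S,4S)-5,7-dihydroxychroman with the free tertiary alcohol, F7. Treatment with MgCl2, Et3N and paraformaldehyde in THF at reflux (ortho-hydroxymethylation at C6 and C8, each followed by hydride transfer to formaldehyde) would give 28 directly, where the fallback rejoins the route at the target.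

**Further compounds**

F1 | step 13 | (2E,6R)-1-bromo-3-methyl-6-[2-(triethylsilyloxy)propan-2-yl]nona-2,8-diene | C=CC[C@H](C(C)(C)O[Si](CC)(CC)CC)CC/C(C)=C/CBr
F2 | step 13 | triethyl({2-[(4R,7E)-7,11-dimethyldodeca-1,7,11-trien-4-yl]propan-2-yl}oxy)silane | C=CC[C@H](C(C)(C)O[Si](CC)(CC)CC)CC/C(C)=C/CCC(C)=C
F3 | step 13 | (2R,3S,4S)-5,7-dihydroxy-2-methyl-3-(3-methylbut-3-en-1-yl)-4-(2-methylpropyl)-2-{(3R)-3-[2-(triethylsilyloxy)propan-2-yl]hex-5-en-1-yl}-3,4-dihydro-2H-chromene-6,8-dicarbaldehyde | C=CC[C@H](C(C)(C)O[Si](CC)(CC)CC)CC[C@@]2(C)Oc3c(C=O)c(O)c(C=O)c(O)c3[C@@H](CC(C)C)[C@@H]2CCC(C)=C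
F4 | step 14 | 5,7-bis(tert-butyldimethylsilyl) ether of 24 | C=CC[C@H](C(C)(C)O[Si](CC)(CC)CC)CC[C@@]2(C)Oc3cc(O[Si](C)(C)C(C)(C)C)cc(O[Si](C)(C)C(C)(C)C)c3[C@@H](CC(C)C)[C@@H]2CCC(C)=C
F5 | step 14 | keto aldehyde from F4 (C2 arm ending in CH2CHO, C3 arm ending in CH2CH2C(O)CH3) | O=CC[C@H](C(C)(C)O[Si](CC)(CC)CC)CC[C@@]2(C)Oc3cc(O[Si](C)(C)C(C)(C)C)cc(O[Si](C)(C)C(C)(C)C)c3[C@@H](CC(C)C)[C@@H]2CCC(C)=O
F6 | step 14 | 5,7-bis(tert-butyldimethylsilyl) ether of 25 | C/C1=C/C[C@H](C(C)(C)O[Si](CC)(CC)CC)CC[C@@]2(C)Oc3cc(O[Si](C)(C)C(C)(C)C)cc(O[Si](C)(C)C(C)(C)C)c3[C@@H](CC(C)C)[C@@H]2CC1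
F7 | step 15 | desilylated 25 (free tertiary alcohol) | C/C1=C/C[C@H](C(C)(C)O)CC[C@@]2(C)Oc3cc(O)cc(O)c3[C@@H](CC(C)C)[C@@H]2CC1
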